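(The runs were generated by integration from invented constants.)

The coupling partner adds to the substrate step by step, through single product and bis adduct to triple product.

| setting | ash | alder | Thursday's | Tuesday's | Wednesday's |
|---|---|---|---|---|---|
| substrate | 5 mM | 5 mM | 5.0 mM | 5.0 mM | 5.0 mM |
| coupling partner | 1.8 mM | 8.5 mM | 12.5 mM | 2.50 mM | 6.00 mM |
| capture agent | 0.50 mM | 0.50 mM | 0.500 mM | 0.500 mM | 0.500 mM |
| remark | run made earlier | run made earlier |  |  |  |
| time |  |  | 3.0 min | 3.0 min | 3.0 min |

| run | time / s | triple product / % | bis adduct / % |
|---|---|---|---|
| ash | 15.0 | 0.1 | 1.4 |
| ash | 40.0 | 0.1 | 1.0 |
| ash | 80.0 | 0 | 1.7 |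
| ash | 120 | 0 | 1.9 |
| alder | 15.0 | 0.4 | 5.2 |
| alder | 40.0 | 1.8 | 9.9 |
| alder | 80.0 | 3.1 | 11.1 |
| alder | 120 | 4.4 | 11.1 |

(standard deviation of a reading: 0.5 percentage points)

- which of these holds the largest part of the substrate at the end of Thursday's (bis adduct / substrate / single product / triple product)
- which of these holds the largest part of the substrate at the end of Tuesday's (bis adduct / substrate / single product / triple product)
- which of these holds the largest part of the substrate at the end of Wednesday's (bis adduct / substrate / single product / triple product)
- how much triple product is there at the end of Wednesday's, in percent of the substrate charged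

- what was read earlier has a scatter of 0.5 percentage points, one standard deviation

Ash's last triple product read 0 %, below the scatter of 0.5 percentage points, so I worked from alder. My zero of the scale was the symmetric case, an assumption: every coupling equally fast. Then one coupling count n, couplings per substrate charged, gives the series: substrate exp(−n), single product n times substrate, bis adduct n/2 times single product, triple product n/3 times bis adduct.

So alder's last pair, 4.4 % on 11.1 %, read n = 1.19, scatter included, but alder was charged 1.70 equivalents. The delivered share, couplings per equivalent of coupling partner charged, therefore read 0.700.

For Wednesday's, at 1.20 equivalents, I then reckoned n = 0.839, below one, so I committed to substrate 43.2 % over single product 36.3 %.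

The forecast gave single product for Thursday's, substrate for Tuesday's, single product for Wednesday's and 1 % triple product there, reasoning that “about 0.5 mM partner remains after single and bis formation”. We parted on Wednesday's.

    substrate + coupling partner → single product + released group (k = 6.80 /M/s)
    coupling partner + single product → bis adduct + released group (k = 3.80 /M/s)
    coupling partner + bis adduct → triple product + released group (k = 4.20 /M/s)
    2 coupling partner → self-condensation product (k = 3.90 /M/s)
    bis adduct + released group → side product (k = 0.920 /M/s)
    single product + capture agent → trapped intermediate (k = 3.90 /M/s)

Wednesday's ended with substrate 42.7 % above single product 37.5 %, a ratio of 0.878 against my count of 0.839, and triple product 2.05 %. At Wednesday's start, the coupling partner, the limiting reagent with 0.40 % of its charge left at the end, fell by self-condensation at 0.0468 /s, faster than the 0.0340 /s on substrate. With 3.0 mM of substrate in Wednesday's recipe, the same share gives n = 1.40, above one, and that neighbour ended with single product 39.4 % above substrate 31.4 %, a ratio of 1.25.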